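Ring E, the C-methyl terminus, is disconnected into a four-carbon 3-ethoxycyclobutenone hanging from ring D through the CH2 bridge and a two-carbon siloxyalkyne. The feature exploited is the substitution of ring E: its oxygen-bearing carbons C2, C4 and C6 alternate with the carbon-bearing C1 (CH2 bridge), C3 (CH3) and C5 (butanoyl). A thermal cyclobutenone–siloxyalkyne benzannulation sets this alternation in one operation, forming two C–C bonds and the arene and leaving only C5 as C–H. Its precursor is the O-methylated pentamer of rings F, A, B, C and D whose ring D carries the racemic CH2-linked cyclobutenone. The chain is grown one ring per flask by chloromethylation and Friedel–Crafts benzylation.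

Key step: step 13

Assumption: ring F after step 9 is drawn as the 3,5-dimethoxy-2,5-dienone and the lactone of step 2 as the 6-butanoyl isomer; a regioisomeric enol ether would converge on the target in step 16, and the 8-butanoyl lactone would converge on 7 in step 3.

Step 1
Reactants: 1 1-(2,4,6-trihydroxyphenyl)butan-1-one
Product: 2 1-(2,4,6-trimethoxyphenyl)butan-1-one
Conditions: Me2SO4 (excess), K2CO3, acetone, reflux
Reagents that add atoms: dimethyl sulfate, COS(=O)(=O)OC
Why: Williamson O-methylation with a hard methylating agent favours O- over C-alkylation, and prolonged reflux also methylates the two hydroxyls that are hydrogen-bonded to the ketone.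

Step 2
Reactants: 1 1-(2,4,6-trihydroxyphenyl)butan-1-one; 3 acrylic acid
Product: 5 6-butanoyl-5,7-dihydroxychroman-2-one, via arylpropanoic acid 4 (not isolated)
Conditions: Amberlyst-15, PhMe, reflux (Dean–Stark)
Reagents that add atoms: none
Why: Acid-catalysed hydroarylation (Friedel–Crafts conjugate addition) onto acrylic acid followed by lactonisation of acid 4; a second C-acylation of the already acylated ring, which would give a chromanone, is disfavoured.

Step 3
Reactants: 5 6-butanoyl-5,7-dihydroxychroman-2-one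
Product: 7 benzyl 3-(3-butanoyl-2,4,6-trimethoxyphenyl)propanoate, via triphenol benzyl ester 6 (not isolated)
Conditions: BnOH, K2CO3, DMF, 60 °C; then Me2SO4, rt → 50 °C
Reagents that add atoms: benzyl alcohol, OCc1ccccc1; dimethyl sulfate, COS(=O)(=O)OC
Why: Alcoholysis of the aryl lactone is pulled to the open ester by deprotonation of the liberated phenol, and Williamson O-methylation of the three phenoxides makes it irreversible; the benzyl ester is chosen because it is later removed without base.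

Step 4
Reactants: 7 benzyl 3-(3-butanoyl-2,4,6-trimethoxyphenyl)propanoate; 2 1-(2,4,6-trimethoxyphenyl)butan-1-one
Product: 9 benzyl ester dimer D–C, via ring D chloride 8 (not isolated)
Conditions: MOMCl (excess), ZnCl2 (cat.), CH2Cl2, 0 °C → rt; volatiles stripped, PhMe chase; then 2 (fivefold excess), ZnCl2 (cat., Et2O solution), CH2Cl2, 0 °C → rt
Reagents that add atoms: chloromethyl methyl ether, COCCl
Why: Blanc chloromethylation at the single free position of ring D and, once the volatile MOMCl is stripped, Friedel–Crafts benzylation of 2 by the readily ionised di-ortho-methoxybenzylic chloride 8, which is used crude because it would not survive chromatography; the excess of cheap 2 keeps its ring to a single alkylation, so ring C retains one free C–H, and the unactivated phenyl ring of the benzyl ester does not compete.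

Step 5
Reactants: 9 benzyl ester dimer D–C; 2 1-(2,4,6-trimethoxyphenyl)butan-1-one
Product: 11 benzyl ester trimer D–C–B, via dimer chloride 10 (not isolated)
Conditions: MOMCl (excess), ZnCl2 (cat.), CH2Cl2, 0 °C → rt; volatiles stripped, PhMe chase; then 2 (fivefold excess), ZnCl2 (cat., Et2O solution), CH2Cl2, 0 °C → rt
Reagents that add atoms: chloromethyl methyl ether, COCCl
Why: The same one-flask cycle of Blanc chloromethylation and Friedel–Crafts benzylation: the only aromatic C–H left on an electron-rich ring of 9 (ring C) is chloromethylated, and chloride 10, which has no free ring position and cannot self-condense, alkylates 2 to add ring B.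

Step 6
Reactants: 11 benzyl ester trimer D–C–B; 2 1-(2,4,6-trimethoxyphenyl)butan-1-one
Product: 13 benzyl ester tetramer D–C–B–A, via trimer chloride 12 (not isolated)
Conditions: MOMCl (excess), ZnCl2 (cat.), CH2Cl2, 0 °C → rt; volatiles stripped, PhMe chase; then 2 (fivefold excess), ZnCl2 (cat., Et2O solution), CH2Cl2, 0 °C → rt
Reagents that add atoms: chloromethyl methyl ether, COCCl
Why: A third cycle of Blanc chloromethylation (at the free position of ring B) and Friedel–Crafts benzylation of excess 2 adds ring A, whose remaining C–H is the only one left on the electron-rich rings; every ring carries an acyl group that slows acid-induced cleavage of the methylene bridges already formed.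

Step 7
Reactants: 1 1-(2,4,6-trihydroxyphenyl)butan-1-one
Product: 14 2-butanoyl-3,5-dihydroxy-4,4-dimethylcyclohexa-2,5-dien-1-one
Conditions: NaOMe, MeI (2.2 equiv), MeOH, 0 °C → rt
Reagents that add atoms: iodomethane, CI
Why: C-Methylation of the phloroglucinol anion in a protic solvent, where hydrogen bonding shields oxygen; the second methylation at the same carbon dearomatises the ring, and under- and over-methylated by-products are removed at this cheap stage.

Step 8
Reactants: 13 benzyl ester tetramer D–C–B–A; 14 2-butanoyl-3,5-dihydroxy-4,4-dimethylcyclohexa-2,5-dien-1-one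
Product: 16 benzyl ester pentamer with free ring F enols, via tetramer chloride 15 (not isolated)
Conditions: MOMCl (excess), ZnCl2 (cat.), CH2Cl2, 0 °C → rt; volatiles stripped, PhMe chase; then 14 (slight excess), ZnCl2 (cat., Et2O solution), CH2Cl2, 0 °C → rt
Reagents that add atoms: chloromethyl methyl ether, COCCl
Why: Blanc chloromethylation of the last free position (ring A) and, after removal of MOMCl, Lewis-acid-catalysed C-benzylation of the cyclic triketone enol 14 (Friedel–Crafts-type): the stabilised benzylic cation is captured at C6, the only unsubstituted ring carbon of 14, and any O-benzyl enol ether re-ionises and is funnelled to the C-alkylated product.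

Step 9
Reactants: 16 benzyl ester pentamer with free ring F enols
Product: 17 benzyl ester pentamer with ring F as bis(methyl enol ether)
Conditions: Me3SiCHN2, PhMe/MeOH, 0 °C → rt
Reagents that add atoms: (trimethylsilyl)diazomethane, C[Si](C)(C)C=[N+]=[N-]
Why: Neutral O-methylation of the two acidic enols (vinylogous acids) with a diazomethane equivalent; they must be blocked because they would be acylated in step 11 and would protonate the siloxyalkyne in step 13.

Step 10
Reactants: 17 benzyl ester pentamer with ring F as bis(methyl enol ether)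
Product: 18 pentamer propanoic acid
Conditions: H2 (1 atm), Pd/C, EtOAc, rt
Reagents that add atoms: none
Why: Hydrogenolysis of the benzyl ester frees the acid without any nucleophile that could attack the ring F vinylogous esters; the fully substituted enol ether double bonds and the twisted di-ortho-substituted aryl ketones are not reduced under these conditions.

Step 11
Reactants: 18 pentamer propanoic acid; 19 ethoxyacetylene
Product: 22 pentamer 3-ethoxycyclobutenone (racemic at C4), via acid chloride 20 (not isolated), via ketene 21 (not isolated)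
Conditions: Me2C=C(Cl)NMe2, CH2Cl2, 0 °C → rt; then 19 (excess), Et3N (slow addition), CH2Cl2, rt
Reagents that add atoms: none
Why: Neutral acid chloride formation with the α-chloroenamine, dehydrochlorination to the monosubstituted ketene 21 and its [2+2] cycloaddition with the ynol ether, whose nucleophilic terminal carbon bonds to the ketene carbonyl carbon, give the 3-ethoxy-4-substituted cyclobutenone; C4 is formed racemic and is destroyed in step 13.

Step 12
Reactants: 23 propyne
Product: 26 1-(triisopropylsiloxy)propyne, via propynyllithium 24 (not isolated), via lithium ynolate 25 (not isolated)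
Conditions: n-BuLi, THF, −78 °C; LiOOt-Bu (from t-BuOOH, LiN(SiMe3)2), −78 → 0 °C; i-Pr3SiOTf, −78 °C → 0 °C
Reagents that add atoms: tert-butyl hydroperoxide, CC(C)(C)OO; triisopropylsilyl trifluoromethanesulfonate, CC(C)[Si](OS(=O)(=O)C(F)(F)F)(C(C)C)C(C)C
Why: Oxidation of the lithium acetylide by lithium tert-butyl peroxide gives the lithium ynolate, which the bulky silyl triflate traps on oxygen (ynolate O-silylation).

Step 13
Reactants: 22 pentamer 3-ethoxycyclobutenone; 26 1-(triisopropylsiloxy)propyne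
Product: 31 protected hexamer phenol, via vinylketene 27 (not isolated), via vinylcyclobutenone 28 (not isolated), via dienylketene 29 (not isolated), via cyclohexadienone 30 (not isolated)
Conditions: PhMe, 80 → 110 °C, sealed tube, 26 in excess
Reagents that add atoms: none
Why: Heat opens the cyclobutenone of 22 by conrotatory 4π electrocyclic cleavage of its C1–C4 bond to the ethoxy-vinylketene 27, whose ketene C=C adds [2+2] to the electron-rich alkyne 26 to give the 4-vinylcyclobutenone 28, and this opens again to the dienylketene 29. Ring E is closed by thermal disrotatory 6π electrocyclisation of 29 between the ketene carbon and the CH2-bearing terminus, and the cyclohexa-2,4-dienone 30 tautomerises to the phenol. The closest known reaction is the Danheiser benzannulation of cyclobutenones with siloxyalkynes to resorcinol monosilyl ethers, used here with a 3-alkoxycyclobutenone. No stereocentre is created, since the racemic C4 of 22 becomes an aromatic carbon. The one selectivity needed is regiochemical, methyl between the new hydroxyl and the siloxy group, and it is secured by polarity: the nucleophilic methyl-bearing alkyne carbon attacks the electrophilic ketene carbonyl carbon. The neutral conditions spare the methylene bridges, the ketones and the ring F enol ethers, and a dienylketene of the wrong geometry can revert through 28 until the productive isomer cyclises.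

Step 14
Reactants: 31 protected hexamer phenol
Product: 32 hexamer with ring E as 5-ethoxy-2-methylresorcinol
Conditions: Bu4NF, AcOH, THF, 0 °C
Reagents that add atoms: none
Why: Fluoride cleavage of the aryl silyl ether, buffered with AcOH so that the ring F vinylogous esters meet no basic fluoride or hydroxide; it exposes the second ring E hydroxyl and unshields C5.

Step 15
Reactants: 32 hexamer with ring E as 5-ethoxy-2-methylresorcinol
Product: 33 protected hexamer with all six butanoyl groups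
Conditions: (PrCO)2O, BF3·OEt2, CH2Cl2, 0 °C → rt; then aq. NaOAc, MeOH
Reagents that add atoms: butanoic anhydride, CCCC(=O)OC(=O)CCC
Why: Friedel–Crafts acylation at C5 of ring E, the only aromatic C–H in the molecule and activated by two hydroxyls and the ethoxy group; BF3 has no nucleophilic halide and spares the methyl ethers, and the acetate work-up breaks the boron chelate of the new o-hydroxy ketone.

Step 16
Reactants: 33 protected hexamer with all six butanoyl groups
Product: 34 CNP0309827.0 (target)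
Conditions: BBr3 (about 30 equiv), CH2Cl2, −78 °C → rt; then H2O
Reagents that add atoms: none
Why: Lewis-acid ether cleavage with BBr3 removes the twelve aryl methyl ethers, the ring E ethyl ether and the two ring F enol methyl ethers; each ring carries a Lewis-acid-bound acyl group that deactivates it towards ipso-protonation and so protects the methylene bridges, and the target has no stereocentre.

Compound list

1 | 1-(2,4,6-trihydroxyphenyl)butan-1-one | CCCC(=O)c1c(O)cc(O)cc1O | starting material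
2 | 1-(2,4,6-trimethoxyphenyl)butan-1-one | CCCC(=O)c1c(OC)cc(OC)cc1OC | intermediate
3 | acrylic acid | C=CC(=O)O | starting material
4 | 3-(3-butanoyl-2,4,6-trihydroxyphenyl)propanoic acid | OC(=O)CCc1c(O)cc(O)c(C(=O)CCC)c1O | intermediate (not isolated)
5 | 6-butanoyl-5,7-dihydroxychroman-2-one | O=C1CCc2c(O1)cc(O)c(C(=O)CCC)c2O | intermediate
6 | benzyl 3-(3-butanoyl-2,4,6-trihydroxyphenyl)propanoate (as its potassium phenoxides) | O=C(CCc1c(O)cc(O)c(C(=O)CCC)c1O)OCc1ccccc1 | intermediate (not isolated)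
7 | benzyl 3-(3-butanoyl-2,4,6-trimethoxyphenyl)propanoate (ring D unit) | O=C(CCc1c(OC)cc(OC)c(C(=O)CCC)c1OC)OCc1ccccc1 | intermediate
8 | benzyl 3-[3-butanoyl-5-(chloromethyl)-2,4,6-trimethoxyphenyl]propanoate (ring D chloride) | O=C(CCc1c(OC)c(CCl)c(OC)c(C(=O)CCC)c1OC)OCc1ccccc1 | intermediate (not isolated)
9 | benzyl ester dimer D–C: benzyl 3-{3-butanoyl-5-[(3-butanoyl-2,4,6-trimethoxyphenyl)methyl]-2,4,6-trimethoxyphenyl}propanoate, ring C with one free C–H | O=C(CCc2c(OC)c(Cc3c(OC)cc(OC)c(C(=O)CCC)c3OC)c(OC)c(C(=O)CCC)c2OC)OCc1ccccc1 | intermediate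
10 | dimer chloride: 9 with CH2Cl at the free position of ring C | O=C(CCc2c(OC)c(Cc3c(OC)c(CCl)c(OC)c(C(=O)CCC)c3OC)c(OC)c(C(=O)CCC)c2OC)OCc1ccccc1 | intermediate (not isolated)
11 | benzyl ester trimer D–C–B: 9 carrying at ring C a CH2-linked 3-butanoyl-2,4,6-trimethoxyphenyl unit (ring B, one free C–H) | O=C(CCc2c(OC)c(Cc3c(OC)c(Cc4c(OC)cc(OC)c(C(=O)CCC)c4OC)c(OC)c(C(=O)CCC)c3OC)c(OC)c(C(=O)CCC)c2OC)OCc1ccccc1 | intermediate
12 | trimer chloride: 11 with CH2Cl at the free position of ring B | O=C(CCc2c(OC)c(Cc3c(OC)c(Cc4c(OC)c(CCl)c(OC)c(C(=O)CCC)c4OC)c(OC)c(C(=O)CCC)c3OC)c(OC)c(C(=O)CCC)c2OC)OCc1ccccc1 | intermediate (not isolated)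
13 | benzyl ester tetramer D–C–B–A: benzyl 3-(ring D)propanoate; rings D, C and B are 5-butanoyl-2,4,6-trimethoxybenzene-1,3-diyl units and ring A a 3-butanoyl-2,4,6-trimethoxyphenyl unit with one free C–H, all joined by CH2 | O=C(CCc2c(OC)c(Cc3c(OC)c(Cc4c(OC)c(Cc5c(OC)cc(OC)c(C(=O)CCC)c5OC)c(OC)c(C(=O)CCC)c4OC)c(OC)c(C(=O)CCC)c3OC)c(OC)c(C(=O)CCC)c2OC)OCc1ccccc1 | intermediate
14 | 2-butanoyl-3,5-dihydroxy-4,4-dimethylcyclohexa-2,5-dien-1-one (ring F unit) | CCCC(=O)C1=C(O)C(C)(C)C(O)=CC1=O | intermediate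
15 | tetramer chloride: 13 with CH2Cl at the free position of ring A | O=C(CCc2c(OC)c(Cc3c(OC)c(Cc4c(OC)c(Cc5c(OC)c(CCl)c(OC)c(C(=O)CCC)c5OC)c(OC)c(C(=O)CCC)c4OC)c(OC)c(C(=O)CCC)c3OC)c(OC)c(C(=O)CCC)c2OC)OCc1ccccc1 | intermediate (not isolated)
16 | benzyl ester pentamer F–A–B–C–D with free ring F enols: ring A of 13 joined by CH2 to C6 of 2-butanoyl-3,5-dihydroxy-4,4-dimethylcyclohexa-2,5-dien-1-one | O=C(CCc2c(OC)c(Cc3c(OC)c(Cc4c(OC)c(Cc5c(OC)c(CC6=C(O)C(C)(C)C(O)=C(C(=O)CCC)C6=O)c(OC)c(C(=O)CCC)c5OC)c(OC)c(C(=O)CCC)c4OC)c(OC)c(C(=O)CCC)c3OC)c(OC)c(C(=O)CCC)c2OC)OCc1ccccc1 | intermediate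
17 | benzyl ester pentamer with ring F as 2-butanoyl-3,5-dimethoxy-4,4-dimethylcyclohexa-2,5-dien-1-one | O=C(CCc2c(OC)c(Cc3c(OC)c(Cc4c(OC)c(Cc5c(OC)c(CC6=C(OC)C(C)(C)C(OC)=C(C(=O)CCC)C6=O)c(OC)c(C(=O)CCC)c5OC)c(OC)c(C(=O)CCC)c4OC)c(OC)c(C(=O)CCC)c3OC)c(OC)c(C(=O)CCC)c2OC)OCc1ccccc1 | intermediate
18 | pentamer propanoic acid: 3-(ring D)propanoic acid of the permethylated pentamer | OC(=O)CCc2c(OC)c(Cc3c(OC)c(Cc4c(OC)c(Cc5c(OC)c(CC6=C(OC)C(C)(C)C(OC)=C(C(=O)CCC)C6=O)c(OC)c(C(=O)CCC)c5OC)c(OC)c(C(=O)CCC)c4OC)c(OC)c(C(=O)CCC)c3OC)c(OC)c(C(=O)CCC)c2OC | intermediate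
19 | ethoxyacetylene | CCOC#C | starting material
20 | acid chloride of 18 | ClC(=O)CCc2c(OC)c(Cc3c(OC)c(Cc4c(OC)c(Cc5c(OC)c(CC6=C(OC)C(C)(C)C(OC)=C(C(=O)CCC)C6=O)c(OC)c(C(=O)CCC)c5OC)c(OC)c(C(=O)CCC)c4OC)c(OC)c(C(=O)CCC)c3OC)c(OC)c(C(=O)CCC)c2OC | intermediate (not isolated)
21 | (ring D)methylketene derived from 20 | O=C=CCc2c(OC)c(Cc3c(OC)c(Cc4c(OC)c(Cc5c(OC)c(CC6=C(OC)C(C)(C)C(OC)=C(C(=O)CCC)C6=O)c(OC)c(C(=O)CCC)c5OC)c(OC)c(C(=O)CCC)c4OC)c(OC)c(C(=O)CCC)c3OC)c(OC)c(C(=O)CCC)c2OC | intermediate (not isolated)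
22 | 3-ethoxy-4-[(ring D)methyl]cyclobut-2-en-1-one of the permethylated pentamer, racemic at C4 | CCOC1=CC(=O)C1Cc2c(OC)c(Cc3c(OC)c(Cc4c(OC)c(Cc5c(OC)c(CC6=C(OC)C(C)(C)C(OC)=C(C(=O)CCC)C6=O)c(OC)c(C(=O)CCC)c5OC)c(OC)c(C(=O)CCC)c4OC)c(OC)c(C(=O)CCC)c3OC)c(OC)c(C(=O)CCC)c2OC | intermediate
23 | propyne | CC#C | starting material
24 | 1-propynyllithium | CC#C[Li] | intermediate (not isolated)
25 | lithium prop-1-yn-1-olate | CC#CO[Li] | intermediate (not isolated)
26 | 1-(triisopropylsiloxy)propyne | CC#CO[Si](C(C)C)(C(C)C)C(C)C | intermediate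
27 | 3-ethoxy-5-(ring D)penta-1,3-dien-1-one (vinylketene; CH2 trans to the ketene carbon) | O=C=C/C(OCC)=C/Cc2c(OC)c(Cc3c(OC)c(Cc4c(OC)c(Cc5c(OC)c(CC6=C(OC)C(C)(C)C(OC)=C(C(=O)CCC)C6=O)c(OC)c(C(=O)CCC)c5OC)c(OC)c(C(=O)CCC)c4OC)c(OC)c(C(=O)CCC)c3OC)c(OC)c(C(=O)CCC)c2OC | intermediate (not isolated)
28 | 4-[1-ethoxy-3-(ring D)prop-1-enyl]-2-methyl-3-(triisopropylsiloxy)cyclobut-2-en-1-one, racemic | CC1=C(O[Si](C(C)C)(C(C)C)C(C)C)C(C1=O)/C(OCC)=C/Cc2c(OC)c(Cc3c(OC)c(Cc4c(OC)c(Cc5c(OC)c(CC6=C(OC)C(C)(C)C(OC)=C(C(=O)CCC)C6=O)c(OC)c(C(=O)CCC)c5OC)c(OC)c(C(=O)CCC)c4OC)c(OC)c(C(=O)CCC)c3OC)c(OC)c(C(=O)CCC)c2OC | intermediate (not isolated)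
29 | 5-ethoxy-2-methyl-7-(ring D)-3-(triisopropylsiloxy)hepta-1,3,5-trien-1-one (dienylketene, cyclisable geometry) | O=C=C(C)/C(O[Si](C(C)C)(C(C)C)C(C)C)=C\C(OCC)=C\Cc2c(OC)c(Cc3c(OC)c(Cc4c(OC)c(Cc5c(OC)c(CC6=C(OC)C(C)(C)C(OC)=C(C(=O)CCC)C6=O)c(OC)c(C(=O)CCC)c5OC)c(OC)c(C(=O)CCC)c4OC)c(OC)c(C(=O)CCC)c3OC)c(OC)c(C(=O)CCC)c2OC | intermediate (not isolated)
30 | 5-ethoxy-2-methyl-6-[(ring D)methyl]-3-(triisopropylsiloxy)cyclohexa-2,4-dien-1-one, racemic | CC1=C(O[Si](C(C)C)(C(C)C)C(C)C)C=C(OCC)C(C1=O)Cc2c(OC)c(Cc3c(OC)c(Cc4c(OC)c(Cc5c(OC)c(CC6=C(OC)C(C)(C)C(OC)=C(C(=O)CCC)C6=O)c(OC)c(C(=O)CCC)c5OC)c(OC)c(C(=O)CCC)c4OC)c(OC)c(C(=O)CCC)c3OC)c(OC)c(C(=O)CCC)c2OC | intermediate (not isolated)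
31 | protected hexamer phenol: ring E is a (6-ethoxy-2-hydroxy-3-methyl-4-triisopropylsiloxyphenyl)methyl group on ring D, with C5 of ring E unsubstituted | Cc1c(O)c(Cc2c(OC)c(Cc3c(OC)c(Cc4c(OC)c(Cc5c(OC)c(CC6=C(OC)C(C)(C)C(OC)=C(C(=O)CCC)C6=O)c(OC)c(C(=O)CCC)c5OC)c(OC)c(C(=O)CCC)c4OC)c(OC)c(C(=O)CCC)c3OC)c(OC)c(C(=O)CCC)c2OC)c(OCC)cc1O[Si](C(C)C)(C(C)C)C(C)C | intermediate
32 | hexamer with ring E as (6-ethoxy-2,4-dihydroxy-3-methylphenyl)methyl | Cc1c(O)c(Cc2c(OC)c(Cc3c(OC)c(Cc4c(OC)c(Cc5c(OC)c(CC6=C(OC)C(C)(C)C(OC)=C(C(=O)CCC)C6=O)c(OC)c(C(=O)CCC)c5OC)c(OC)c(C(=O)CCC)c4OC)c(OC)c(C(=O)CCC)c3OC)c(OC)c(C(=O)CCC)c2OC)c(OCC)cc1O | intermediate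
33 | protected hexamer with ring E as (5-butanoyl-6-ethoxy-2,4-dihydroxy-3-methylphenyl)methyl | Cc1c(O)c(Cc2c(OC)c(Cc3c(OC)c(Cc4c(OC)c(Cc5c(OC)c(CC6=C(OC)C(C)(C)C(OC)=C(C(=O)CCC)C6=O)c(OC)c(C(=O)CCC)c5OC)c(OC)c(C(=O)CCC)c4OC)c(OC)c(C(=O)CCC)c3OC)c(OC)c(C(=O)CCC)c2OC)c(OCC)c(C(=O)CCC)c1O | intermediate
34 | CNP0309827.0 (achiral, no stereocentre) | CCCC(=O)C1=C(O)C(C)(C)C(O)=C(Cc2c(O)c(Cc3c(O)c(Cc4c(O)c(Cc5c(O)c(Cc6c(O)c(C)c(O)c(C(=O)CCC)c6O)c(O)c(C(=O)CCC)c5O)c(O)c(C(=O)CCC)c4O)c(O)c(C(=O)CCC)c3O)c(O)c(C(=O)CCC)c2O)C1=O | target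

Total step count: 16. Longest linear sequence: 13 steps (steps 2, 3, 4, 5, 6, 8, 9, 10, 11, 13, 14, 15, 16).

Steps most likely to fail

Step 13. The ethoxy-vinylketene may dimerise or decompose before the bimolecular [2+2] with the siloxyalkyne, which the bulk of the pentamer slows, and the siloxyalkyne may be lost by thermal isomerisation to a silylketene. In the fallback, ring E is not built but brought in as a finished arene, and the chain is grown from that end by the chloromethylation and benzylation cycle of steps 4 to 6. It sets out from 2 and comes back to the route at target 34. Commercial 2,4,6-trimethoxytoluene is butanoylated (PrCOCl, SnCl4, CH2Cl2, −10 °C) to 1-(2,4,6-trimethoxy-3-methylphenyl)butan-1-one F1, which is chloromethylated (MOMCl, ZnCl2) at its only free position to the ring E benzylic chloride F2. ZnCl2-catalysed benzylation of excess 2 with it gives the dimer E–D F3, and chloromethylation of its one free position the dimer chloride F4. Two further cycles with 2 give in turn the trimer E–D–C F5, the trimer chloride F6, the tetramer E–D–C–B F7 and the tetramer chloride F8. A last benzylation of 2 gives the pentamer E–D–C–B–A F9, chloromethylation the pentamer chloride F10, and coupling with 14 as in step 8 the hexamer with free ring F enols F11. BBr3 cleavage of its fifteen aryl methyl ethers gives 34.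

Step 16. Ipso-protonation of a ring followed by retro-Friedel–Crafts cleavage could redistribute the methylene bridges, or the cleavage could stall at partly methylated stages because the boron reagent is sequestered by the many chelating carbonyls. The fallback stages the deprotection by mechanism; it sets out from 33 and comes back at 34. BCl3 (CH2Cl2, −78 °C → rt, then 1 M HCl/THF) cleaves by chelation control the ethyl ether and the eight methyl ethers that flank the aryl ketones, and also the two ring F enol ethers. This leaves the tetramethyl ether F12, in which every ring is already a deactivated o-hydroxy ketone. Its four hindered methoxy groups para to the butanoyl groups are then removed by hard-acid and soft-nucleophile demethylation (AlCl3, EtSH, CH2Cl2, 0 °C) to give 34.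

Step 8. Chloromethylation of the crowded ring A position could be incomplete, and capture of the benzylic cation on enol oxygen, ionisation without productive capture or loss of the chloride by hydrolysis could erode the coupling. The fallback forms the same bond with reversed oxidation level and without a benzylic halide; it sets out from tetramer 13 and comes back at 16. Rieche formylation (Cl2CHOMe, TiCl4, CH2Cl2, −78 → 0 °C) at the free position of ring A gives the tetramer aldehyde F13. Three-component reductive alkylation of 14 with it (Hantzsch ester, L-proline cat., CH2Cl2, rt; Knoevenagel condensation, then hydride transfer to the alkylidene triketone) gives 16.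

Further compounds

F1 | step 13 | 1-(2,4,6-trimethoxy-3-methylphenyl)butan-1-one | CCCC(=O)c1c(OC)cc(OC)c(C)c1OC
F2 | step 13 | 1-[3-(chloromethyl)-2,4,6-trimethoxy-5-methylphenyl]butan-1-one | CCCC(=O)c1c(OC)c(CCl)c(OC)c(C)c1OC
F3 | step 13 | permethylated dimer E–D with one free C–H on ring D | CCCC(=O)c1c(OC)c(C)c(OC)c(Cc2c(OC)c(C(=O)CCC)c(OC)cc2OC)c1OC
F4 | step 13 | dimer E–D with CH2Cl on ring D | CCCC(=O)c1c(OC)c(C)c(OC)c(Cc2c(OC)c(C(=O)CCC)c(OC)c(CCl)c2OC)c1OC
F5 | step 13 | permethylated trimer E–D–C with one free C–H on ring C | CCCC(=O)c1c(OC)c(C)c(OC)c(Cc2c(OC)c(C(=O)CCC)c(OC)c(Cc3c(OC)c(C(=O)CCC)c(OC)cc3OC)c2OC)c1OC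
F6 | step 13 | trimer E–D–C with CH2Cl on ring C | CCCC(=O)c1c(OC)c(C)c(OC)c(Cc2c(OC)c(C(=O)CCC)c(OC)c(Cc3c(OC)c(C(=O)CCC)c(OC)c(CCl)c3OC)c2OC)c1OC
F7 | step 13 | permethylated tetramer E–D–C–B with one free C–H on ring B | CCCC(=O)c1c(OC)c(C)c(OC)c(Cc2c(OC)c(C(=O)CCC)c(OC)c(Cc3c(OC)c(C(=O)CCC)c(OC)c(Cc4c(OC)c(C(=O)CCC)c(OC)cc4OC)c3OC)c2OC)c1OC
F8 | step 13 | tetramer E–D–C–B with CH2Cl on ring B | CCCC(=O)c1c(OC)c(C)c(OC)c(Cc2c(OC)c(C(=O)CCC)c(OC)c(Cc3c(OC)c(C(=O)CCC)c(OC)c(Cc4c(OC)c(C(=O)CCC)c(OC)c(CCl)c4OC)c3OC)c2OC)c1OC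
F9 | step 13 | permethylated pentamer E–D–C–B–A with one free C–H on ring A | CCCC(=O)c1c(OC)c(C)c(OC)c(Cc2c(OC)c(C(=O)CCC)c(OC)c(Cc3c(OC)c(C(=O)CCC)c(OC)c(Cc4c(OC)c(C(=O)CCC)c(OC)c(Cc5c(OC)c(C(=O)CCC)c(OC)cc5OC)c4OC)c3OC)c2OC)c1OC
F10 | step 13 | pentamer E–D–C–B–A with CH2Cl on ring A | CCCC(=O)c1c(OC)c(C)c(OC)c(Cc2c(OC)c(C(=O)CCC)c(OC)c(Cc3c(OC)c(C(=O)CCC)c(OC)c(Cc4c(OC)c(C(=O)CCC)c(OC)c(Cc5c(OC)c(C(=O)CCC)c(OC)c(CCl)c5OC)c4OC)c3OC)c2OC)c1OC
F11 | step 13 | hexamer with rings A to E as trimethyl ethers and free ring F enols | CCCC(=O)c1c(OC)c(C)c(OC)c(Cc2c(OC)c(C(=O)CCC)c(OC)c(Cc3c(OC)c(C(=O)CCC)c(OC)c(Cc4c(OC)c(C(=O)CCC)c(OC)c(Cc5c(OC)c(C(=O)CCC)c(OC)c(CC6=C(O)C(C)(C)C(O)=C(C(=O)CCC)C6=O)c5OC)c4OC)c3OC)c2OC)c1OC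
F12 | step 16 | hexamer retaining only the four methoxy groups para to the butanoyl groups of rings A to D | CCCC(=O)C1=C(O)C(C)(C)C(O)=C(Cc2c(OC)c(Cc3c(OC)c(Cc4c(OC)c(Cc5c(OC)c(Cc6c(O)c(C)c(O)c(C(=O)CCC)c6O)c(O)c(C(=O)CCC)c5O)c(O)c(C(=O)CCC)c4O)c(O)c(C(=O)CCC)c3O)c(O)c(C(=O)CCC)c2O)C1=O
F13 | step 8 | tetramer aldehyde: 13 with CHO at the free position of ring A | O=C(CCc2c(OC)c(Cc3c(OC)c(Cc4c(OC)c(Cc5c(OC)c(C=O)c(OC)c(C(=O)CCC)c5OC)c(OC)c(C(=O)CCC)c4OC)c(OC)c(C(=O)CCC)c3OC)c(OC)c(C(=O)CCC)c2OC)OCc1ccccc1
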